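**Assumptions:** Bonannione A is taken as (2S)-6-geranyl-5,7,4'-trihydroxyflavanone, which matches the given SMILES (C2 = S). Enantiopure (2S)-naringenin is assumed to be purchasable; its ee should be checked by chiral HPLC before use.

## Retrosynthetic overview

1. The only stereocentre (C2) and both rings of the chromanone core are bought intact in (2S)-naringenin; no ring is formed in the route.
2. Key disconnection: the C6–C1'' aryl–geranyl bond, made by an O5→C6 [1,3]-sigmatropic-type geranyl shift of the 5-O-geranyl ether on montmorillonite K10. C6 is the only free position ortho to O5 (C4a is blocked), and the (E)-olefin is carried over unchanged.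
3. The 5-O-geranyl ether comes from a Mitsunobu reaction with geraniol on the chelated 5-OH, exposed by selective 7,4'-di-O-acetylation.
4. The acetates are removed last under neutral conditions, so C2 never sees base strong enough for retro-oxa-Michael racemisation.

## Route

**Step 1**
Reactants: 1, (2S)-naringenin [(2S)-5,7-dihydroxy-2-(4-hydroxyphenyl)chroman-4-one]; 2, acetic anhydride
Product: 3, (2S)-7,4'-di-O-acetylnaringenin [(2S)-7-acetoxy-2-(4-acetoxyphenyl)-5-hydroxychroman-4-one]
Conditions: Ac2O (2.1 equiv), pyridine, 0 °C → rt, 3–4 h
Reagents that add atoms: acetic anhydride, CC(=O)OC(C)=O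
Why: Regioselective O-acylation: the 5-OH is hydrogen-bonded to the C4 carbonyl and far less nucleophilic, so only the 7- and 4'-OH react with a controlled amount of Ac2O, and C2 is untouched.

**Step 2**
Reactants: 3, (2S)-7,4'-di-O-acetylnaringenin; 4, geraniol [(2E)-3,7-dimethylocta-2,6-dien-1-ol]
Product: 5, (2S)-7,4'-di-O-acetyl-5-O-geranylnaringenin [(2S)-7-acetoxy-2-(4-acetoxyphenyl)-5-{[(2E)-3,7-dimethylocta-2,6-dien-1-yl]oxy}chroman-4-one]
Conditions: geraniol (1.5 equiv), PPh3 (1.5 equiv), DIAD (1.5 equiv), THF, 0 °C → rt, 12 h
Reagents that add atoms: geraniol, CC(C)=CCC/C(C)=C/CO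
Why: Mitsunobu etherification of the only free phenol; SN2 at the primary allylic carbon keeps the (E)-olefin, and the near-neutral medium leaves the acetates and C2 intact.

**Step 3 (key step)**
Reactants: 5, (2S)-7,4'-di-O-acetyl-5-O-geranylnaringenin
Product: 6, (2S)-7,4'-di-O-acetyl-6-geranylnaringenin [(2S)-7-acetoxy-2-(4-acetoxyphenyl)-6-[(2E)-3,7-dimethylocta-2,6-dien-1-yl]-5-hydroxychroman-4-one]
Conditions: montmorillonite K10 (oven-dried, about 2 g per g of 5), CH2Cl2, 0 °C, 1–2 h, then filter; separate the minor C8 isomer by chromatography
Reagents that add atoms: none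
Why: Clay-promoted [1,3]-sigmatropic O→C geranyl shift via a tight ion pair delivers the unrearranged (E)-geranyl unit to the adjacent C6, whereas the concerted [3,3] pathway would give the reverse linalyl unit at C6 or, after Cope, geranyl at C8; the acidic, non-basic conditions do not epimerise C2.

**Step 4**
Reactants: 6, (2S)-7,4'-di-O-acetyl-6-geranylnaringenin
Product: 7, bonannione A [(2S)-6-geranyl-5,7,4'-trihydroxyflavanone]
Conditions: NH4OAc (10 equiv), MeOH–H2O (4:1), rt, 8–12 h
Reagents that add atoms: none
Why: Neutral transacylation cleaves the aryl acetates at about pH 7, which avoids base-induced chalcone ring-opening (C2 stays S) and acid-induced cyclisation of the geranyl chain onto the flanking phenols.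

## Compound list

1 | (2S)-naringenin | O=C1C[C@@H](c2ccc(O)cc2)Oc2cc(O)cc(O)c12 | starting material
2 | acetic anhydride | CC(=O)OC(C)=O | starting material
3 | (2S)-7,4'-di-O-acetylnaringenin | O=C1C[C@@H](c2ccc(OC(C)=O)cc2)Oc2cc(OC(C)=O)cc(O)c12 | intermediate
4 | geraniol | CC(C)=CCC/C(C)=C/CO | starting material
5 | (2S)-7,4'-di-O-acetyl-5-O-geranylnaringenin | CC(C)=CCC/C(C)=C/COc1cc(OC(C)=O)cc2c1C(=O)C[C@@H](c1ccc(OC(C)=O)cc1)O2 | intermediate
6 | (2S)-7,4'-di-O-acetyl-6-geranylnaringenin | CC(C)=CCC/C(C)=C/Cc1c(OC(C)=O)cc2c(c1O)C(=O)C[C@@H](c1ccc(OC(C)=O)cc1)O2 | intermediate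
7 | bonannione A, (2S)-6-geranylnaringenin | CC(C)=CCC/C(C)=C/Cc1c(O)cc2c(c1O)C(=O)C[C@@H](c1ccc(O)cc1)O2 | target

## Summary

Total step count: 4. Longest linear sequence: 4.

Steps most likely to fail:

1. **Step 3 (K10 geranyl shift).** Risks are loss of the geranyl group, some C8 isomer, and clay-catalysed cyclisation of the product to a chroman or of the geranyl chain. Fallback: switch to a concerted [3,3] route. O-alkylate 3 at O5 with methyl linalyl carbonate under Pd(PPh3)4 to give the tertiary 5-O-linalyl ether, then run a Eu(fod)3-catalysed aromatic Claisen rearrangement. This can only deliver to C6 and gives the normal geranyl chain by allylic inversion; the E/Z mixture is separated on AgNO3-silica.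
2. **Step 2 (Mitsunobu at the hindered, chelated 5-OH).** Risks are low conversion or SN2' (linalyl ether) by-products. Fallback: replace the Mitsunobu with silver-assisted alkylation (geranyl bromide, Ag2O, CH2Cl2, rt), which is also non-basic toward C2.
3. **Step 4 (deacetylation and stereochemical integrity).** Risks are incomplete cleavage or partial racemisation at C2 if the medium becomes basic. Fallback: change the protecting-group strategy to 7,4'-bis-TBS ethers (TBSCl, imidazole in step 1; Et3N·3HF in THF at the end), so no acyl-transfer step is needed.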